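Remark on the chemistry: 1 and 18 are taken to be purchasable. Positions are numbered from the carboxyl-bearing carbon (C1) of each benzoate ring, and O2 and O4 mean the oxygens on C2 and C4. The atom mapping of the key step was checked and found consistent: pyran C2, C3, C4, C5 become C6, C1, C2, C3 of ring C, and the CH2 and acetal carbons of the ketene acetal become C5 and C4.

## Structural features

The target is an achiral tridepside: three benzene rings joined head to tail by two aryl ester bonds. The C1 carbonyl of ring A is esterified by O4 of ring B, the C1 carbonyl of ring B by O4 of ring C, and C1 of ring C carries the free carboxylic acid. Ring A is a 2-hydroxy-4,5-dimethoxy-6-methylbenzoyl unit; rings B and C are both 2-hydroxy-6-methyl-4-oxybenzoyl (orsellinate) units. There is no stereocentre, so all selectivity questions concern regio- and chemoselectivity. The fragile groups are the two aryl esters (opened by hydroxide, alkoxide or amines and open to transacylation by phenoxide), the salicylic acid of ring C (decarboxylation under heat or strong acid) and the electron-rich rings (halogenation, oxidation). Every ester carbonyl lies between an ortho oxygen and an ortho methyl group, so each acylation takes place at a hindered centre. The real difficulty is differentiation: in rings B and C O4 must be acylated while O2 ends free, ring B needs a carboxyl that can be activated while that of ring C stays masked, and ring A needs six substituents in one fixed order. The key step uses the C6(methyl)–C1(carboxyl)–C2(oxygen)–C3(H) edge of ring C, which is the C2–C3–C4–C5 edge of a 6-oxo-6H-pyran-3-carboxylate, and the C4(oxygen)–C5(H) pair, which is a ketene acetal; cycloaddition with loss of CO2 builds ring C with O4 free beside a protected O2.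

## Logic of the disconnections

25 from 24. Only protecting groups are removed: the four O–CH2Ph bonds (the ethers on O2 of rings A, B and C and the ring C ester) are cut. Hydrogenolysis is neutral, so both aryl esters and the salicylic acid should survive. The demand is that every mask is a benzyl group and that nothing else is reducible.

24 from 22 and 11 (through 23). The ester bond between the ring B carbonyl and O4 of ring C is cut. This is the most convergent cut and separates the ring A work from the ring C work. The forward acylation at a carbonyl with two ortho substituents needs a strongly activated acyl group, so 22 may carry no free hydroxyl and 11 must offer O4 as its only nucleophile.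

22 from 21 and 21 from 20. The ring B carboxyl is traced back to a formyl group and the O2 benzyl ether of ring B to the free phenol. A formyl group is a carboxyl equivalent orthogonal to benzyl esters and ethers, it lets ring B come from 18, and its hydrogen bond to O2–H keeps O2 out of the preceding acylation. The forward steps must oxidise a hindered aldehyde and alkylate a chelated phenol without touching the ring A aryl ester.

20 from 17 and 18 (through 19). The ester bond between the ring A carbonyl and O4 of ring B is cut, giving a one-ring acid and a purchasable dihydroxy aldehyde. The forward step must acylate O4 and leave the chelated O2–H alone.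

17 from 16, 16 from 15 and 15 from 14. The carboxyl is taken back to a formyl group, the O2 benzyl group is removed, and the bond between ring A C1 and the formyl carbon is cut. This leaves a phenol with two free ortho positions and no free para position. The forward formylation must choose the ortho carbon next to the methyl group over the one next to the methoxy group.

14 from 12 (through 13). The C–O bond of the phenol is cut back to a C–H bond. The precursor is a cheap trisubstituted benzene whose only C–H without an ortho neighbour is the one required. The forward step needs a sterically governed C–H functionalisation.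

11 from 5 and 7 (through 8, 9 and 10). Ring C bonds C5–C6 and C3–C4 are cut. The four contiguous substituents are moved onto a pyranone in which the two oxygens are different by construction, and the remaining two carbons become a two-carbon nucleophile that delivers O4 as a labile silyl ether. The forward cycloaddition needs a polarity-matched orientation and has to overcome the donor effect of the O4 ether. That ether is kept as benzyl on purpose: an acyl or carbonate group would make the diene more electron-poor, but it would turn 5 into an acyl donor towards 7 and leave an aryl carbonate that could scramble in the later acylation.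

5 from 4. The O–CH2Ph bond on the pyran O4 is cut. The forward step must alkylate oxygen and not the nucleophilic ring carbon (pyran C5), which argues for Mitsunobu conditions over a benzyl halide and base.

4 from 1 and 2 (through 3). The lactone bond O1–C6 of the pyran and the bond between pyran C2 and C3 are cut, leading to a symmetrical keto diester and an acetyl donor. The forward sequence needs C-acylation and a ring closure mild enough for benzyl esters.

7 from 6. One O–Si bond is cut. The forward step is O-silylation of an ester enolate.

## Other disconnections considered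

Alternative 1: Ring A made at the cyclohexane-1,3-dione level.
- Cut: A1–A6 and A3–A4.
- Forward key step: the sodium enolate (NaH) of benzyl 3-oxobutanoate A2 would add in Michael fashion to methyl (Z)-2-methoxybut-2-enoate A3. The ketone enolate of the adduct would then close on the methyl ester (Claisen condensation, 6-exo-trig) to give racemic benzyl trans-2-hydroxy-5-methoxy-6-methyl-4-oxocyclohex-1-ene-1-carboxylate A1.
- In favour: two simple acyclic esters and a classical annulation. The ring A pattern follows from connectivity alone, so the regiochemical question of step 6 does not arise; on this point the alternative is the better plan.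
- Against: A3 has a donor on its alpha carbon and an alkyl group on its beta carbon and should be a sluggish acceptor. The methoxide set free on ring closure can exchange the benzyl ester. A1 must still be dehydrogenated, its new C4 hydroxyl methylated selectively beside the C2 hydroxyl, and its two stereocentres are discarded.
- Comparison: both plans rest on polarity-matched additions of enolate-type nucleophiles. Annulation, aromatisation, methylation and ester cleavage equal steps 5 to 8 in number, but they end in a ring A acid with a free C2 hydroxyl. The differentiation of O2 and O4 in ring C is left unsolved, whereas the chosen key step solves it in the ring-forming event.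

Alternative 2: Ring A assembled last by carbene benzannulation.
- Cut: A5–A6, A1–A2 and A2–A3.
- Forward key step: a Dötz benzannulation. The alkenyl carbene complex (CO)5Cr=C(OMe)C(OMe)=CH2 A5, one CO ligand and the but-2-ynoate A6 of the protected ring B–ring C phenol would merge to the phenol A4, the tribenzyl-protected target with the ring A C2 hydroxyl already free.
- In favour: the highest convergence of all the plans. A hexasubstituted ring with both methoxy groups is made in one step, ring A needs no protecting group, and the finish is the same single hydrogenolysis. In convergence and in the length of the ring A branch it is better than the chosen plan.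
- Against: alkynoates are electron-poor alkynes and are expected to insert slowly. The required orientation (ester carbon next to the CO-derived carbon) rests on a steric preference that is small when methyl competes with an ester. A6 is an activated aryl ester and an acyl donor. The chromium is stoichiometric, and the arene must be freed from the metal although the product is an easily oxidised hydroquinone monoether.
- Comparison: neither key step has precedent on its exact substitution pattern. The pyranone route puts that risk on a small early intermediate, whereas the benzannulation would stake the complete ring B–ring C ester, which still needs the ring C chemistry of steps 1 to 4. The alternative is the more elegant structurally; the chosen plan is better in where the risk is placed.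

Alternative 3: Ring C from a diazo ketone and a siloxyalkyne.
- Cut: C5–C6, C2–C3, C4–C5 and C1–C2.
- Forward key step: a photochemical Danheiser benzannulation. Irradiation of benzyl (2E)-5-diazo-3-methyl-4-oxopent-2-enoate A8 would give a vinylketene by Wolff rearrangement. This would add (ethynyloxy)tri(propan-2-yl)silane A9 in a (2+2) fashion, and heating would lead through 4π opening and 6π closure to benzyl 2-hydroxy-6-methyl-4-[(triisopropylsilyl)oxy]benzoate A7.
- In favour: four bonds in one operation, a regiochemistry set by the polarisation of the siloxyalkyne, and neutral conditions without a large excess of a dienophile. Fluoride would give benzyl 2,4-dihydroxy-6-methylbenzoate A10, whose chelated O2–H can stay free while O4 is acylated. In regiochemical certainty the alternative is the better, and in oxygen differentiation the equal, of the chosen plan.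
- Against: A8 is an acceptor-substituted diazo ketone that needs a regiodefined half ester of a methylbutenedioic acid and a hazardous diazoalkane acylation. A9 is sensitive and has to be made. The electrocyclisation must close on the ester-bearing carbon, and photochemistry limits scale.
- Comparison: both plans build ring C with loss of a small molecule (N2 there, CO2 here). The alternative needs about twice as many operations as steps 1 to 4 to reach the ring C phenol and uses unstable intermediates; the chosen plan uses bench-stable compounds but a deactivated diene.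

Key step: step 4

## Route

Step 1
Reactants: 1 dibenzyl 3-oxopentanedioate; 2 acetyl chloride
Product: 4 benzyl 4-hydroxy-2-methyl-6-oxo-6H-pyran-3-carboxylate, via dibenzyl 2-acetyl-3-oxopentanedioate 3 (not isolated)
Conditions: MgCl2, pyridine, CH2Cl2, 0 °C to rt; aq. HCl wash, crude 3 taken on; DBU, toluene, 90 °C; aq. HCl
Reagents that add atoms: none
Why: Magnesium chelation lets pyridine deprotonate the CH2 of 1 and directs acetyl chloride to carbon (magnesium-enolate C-acylation). The acetyl enolate oxygen of 3 then attacks the distal benzyl ester (6-exo-trig enol lactonisation of a 3,5-dioxo ester), expelling benzyl alcohol and giving the pyranone as its DBU salt until acidification.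

Step 2
Reactants: 4 benzyl 4-hydroxy-2-methyl-6-oxo-6H-pyran-3-carboxylate
Product: 5 benzyl 4-(benzyloxy)-2-methyl-6-oxo-6H-pyran-3-carboxylate
Conditions: BnOH, PPh3, DIAD, THF, 0 °C to rt
Reagents that add atoms: benzyl alcohol, OCc1ccccc1
Why: Mitsunobu etherification: the acidic vinylogous acid 4 protonates the betaine and its O4 oxygen displaces the benzyloxyphosphonium by SN2. This avoids the ring C-benzylation that competes when a benzyl halide and base are used.

Step 3
Reactants: 6 trimethylsilyl acetate
Product: 7 1,1-bis[(trimethylsilyl)oxy]ethene
Conditions: LiN(iPr)2 (commercial solution), THF, −78 °C; Me3SiCl, −78 °C to rt; filtration under argon, distillation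
Reagents that add atoms: chlorotrimethylsilane, C[Si](C)(C)Cl
Why: Ester enolate O-silylation: the amide base removes an acetyl proton at low temperature and the hard silyl chloride traps the enolate on oxygen, giving the ketene bis(silyl) acetal.

Step 4
Reactants: 5 benzyl 4-(benzyloxy)-2-methyl-6-oxo-6H-pyran-3-carboxylate; 7 1,1-bis[(trimethylsilyl)oxy]ethene
Product: 11 benzyl 2-(benzyloxy)-4-hydroxy-6-methylbenzoate, via bridged lactone cycloadduct 8 (not isolated), via bis(silyloxy)cyclohexadiene 9 (not isolated), via aryl trimethylsilyl ether 10 (not isolated)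
Conditions: 7 (3 equiv), toluene, argon, sealed tube, 120 °C; then 1 M HCl, THF, rt
Reagents that add atoms: none
Why: The electron-rich C=C of 7 and the ester-activated diene of 5 should combine in an inverse-electron-demand Diels–Alder reaction, either concerted and asynchronous or, in the limit, a Mukaiyama–Michael addition followed by 6-(enolexo)-exo-trig closure of the lactone dienolate on the bis(silyloxy)carbenium ion; in both cases ring C closes by (4+2) annulation as the carbocycle of 8. The nucleophilic CH2 of 7 bonds to the methyl-bearing pyran C2, which is beta to the benzyl ester and vinylogous to the lactone carbonyl, and the acetal carbon bonds to pyran C5, alpha to the lactone carbonyl; this polarity match sets the new bonds C5–C6 and C3–C4 of ring C. At the reaction temperature 8 should lose CO2 by retro-(4+2) cleavage to 9, whose only way to aromaticity is 1,2-elimination of trimethylsilanol from the CH2–C(OSiMe3)2 unit; as both acetal substituents are the same, one arene 10 results. Acidic work-up hydrolyses only the aryl silyl ether, so O4 is freed while O2 stays benzylated. The closest known reaction type is the cycloaddition of 2-pyranone carboxylates with ketene acetals with loss of CO2 and an alcohol; the 4-benzyloxy donor and the methyl group at the attacked carbon are the untried elements, hence the excess of 7 and the heat. The two bridgehead stereocentres of 8 vanish with CO2 and 11 has none, so only regioselectivity is needed. Chemoselectivity rests on the fact that a neutral silyl ketene acetal does not attack the benzyl ester or the lactone carbonyl without activation.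

Step 5
Reactants: 12 1,2-dimethoxy-3-methylbenzene
Product: 14 3,4-dimethoxy-5-methylphenol, via pinacol arylboronate 13 (not isolated)
Conditions: B2pin2, [Ir(OMe)(cod)]2 (cat., cod = cycloocta-1,5-diene), 4,4′-di-tert-butyl-2,2′-bipyridine, THF, 80 °C; then 30% H2O2, aq. NaOH, 0 °C
Reagents that add atoms: hydrogen peroxide, OO
Why: Iridium-catalysed C–H borylation is sterically controlled and should go to the only C–H of 12 without an ortho substituent. Peroxide then converts the C–B bond into C–O at the same carbon by 1,2-aryl migration.

Step 6
Reactants: 14 3,4-dimethoxy-5-methylphenol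
Product: 15 2-hydroxy-4,5-dimethoxy-6-methylbenzaldehyde
Conditions: MgCl2, Et3N, paraformaldehyde, MeCN, reflux; 1 M HCl
Reagents that add atoms: paraformaldehyde (as formaldehyde), C=O
Why: Magnesium-mediated ortho-formylation of phenols: the magnesium phenoxide delivers formaldehyde to an ortho carbon and a second formaldehyde oxidises the benzylic alkoxide by hydride transfer. Of the two ortho carbons, the one next to the methyl group is para to the in-plane C3 methoxy group and is not flanked by two oxygens, the preference familiar from orcinol derivatives.

Step 7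
Reactants: 15 2-hydroxy-4,5-dimethoxy-6-methylbenzaldehyde
Product: 16 2-(benzyloxy)-4,5-dimethoxy-6-methylbenzaldehyde
Conditions: BnBr, K2CO3, DMF, 50 °C
Reagents that add atoms: benzyl bromide, BrCc1ccccc1
Why: Williamson etherification: K2CO3 in DMF breaks the hydrogen bond of the salicylaldehyde and the phenoxide displaces bromide.

Step 8
Reactants: 16 2-(benzyloxy)-4,5-dimethoxy-6-methylbenzaldehyde
Product: 17 2-(benzyloxy)-4,5-dimethoxy-6-methylbenzoic acid
Conditions: NaClO2, NaH2PO4, 2-methylbut-2-ene, t-BuOH/THF/H2O, rt
Reagents that add atoms: sodium chlorite, [Na+].[O-]Cl=O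
Why: Pinnick oxidation: chlorous acid adds to the aldehyde and fragments to the acid. The hypochlorous acid formed is trapped by the alkene, which protects the electron-rich ring from chlorination.

Step 9
Reactants: 17 2-(benzyloxy)-4,5-dimethoxy-6-methylbenzoic acid; 18 2,4-dihydroxy-6-methylbenzaldehyde
Product: 20 4-formyl-3-hydroxy-5-methylphenyl 2-(benzyloxy)-4,5-dimethoxy-6-methylbenzoate, via acid chloride 19 (not isolated)
Conditions: (COCl)2, DMF (cat.), CH2Cl2, 0 °C to rt, evaporation; then 18, Et3N, DMAP (cat.), CH2Cl2, 0 °C to rt
Reagents that add atoms: none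
Why: Acid chloride formation through the chloroiminium ion, then base-mediated acylation of a phenol. The 4-hydroxyl of 18 is the more acidic and is unhindered, while the 2-hydroxyl is held in a hydrogen bond to the formyl group, so the hindered acyl chloride should go to O4.

Step 10
Reactants: 20 4-formyl-3-hydroxy-5-methylphenyl 2-(benzyloxy)-4,5-dimethoxy-6-methylbenzoate
Product: 21 3-(benzyloxy)-4-formyl-5-methylphenyl 2-(benzyloxy)-4,5-dimethoxy-6-methylbenzoate
Conditions: BnBr, K2CO3, DMF, rt
Reagents that add atoms: benzyl bromide, BrCc1ccccc1
Why: Williamson etherification of the remaining chelated phenol. The aryl ester carbonyl is shielded by its two ortho substituents and should resist carbonate and phenoxide at room temperature.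

Step 11
Reactants: 21 3-(benzyloxy)-4-formyl-5-methylphenyl 2-(benzyloxy)-4,5-dimethoxy-6-methylbenzoate
Product: 22 2-(benzyloxy)-4-{[2-(benzyloxy)-4,5-dimethoxy-6-methylbenzoyl]oxy}-6-methylbenzoic acid
Conditions: NaClO2, NaH2PO4, 2-methylbut-2-ene, t-BuOH/THF/H2O, rt
Reagents that add atoms: sodium chlorite, [Na+].[O-]Cl=O
Why: Pinnick oxidation in a weakly acidic buffer, which leaves the aryl ester and the benzyl ethers untouched.

Step 12
Reactants: 22 2-(benzyloxy)-4-{[2-(benzyloxy)-4,5-dimethoxy-6-methylbenzoyl]oxy}-6-methylbenzoic acid; 11 benzyl 2-(benzyloxy)-4-hydroxy-6-methylbenzoate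
Product: 24 benzyl 2-(benzyloxy)-4-{[2-(benzyloxy)-4-{[2-(benzyloxy)-4,5-dimethoxy-6-methylbenzoyl]oxy}-6-methylbenzoyl]oxy}-6-methylbenzoate, via two-ring acid chloride 23 (not isolated)
Conditions: (COCl)2, DMF (cat.), CH2Cl2, 0 °C to rt, evaporation; then 11, Et3N, DMAP, CH2Cl2, rt
Reagents that add atoms: none
Why: Acid chloride formation and DMAP-assisted acylation of the single free phenol of 11. The existing ring A ester is more hindered and far less electrophilic than the acyl chloride, so transacylation should not compete.

Step 13
Reactants: 24 benzyl 2-(benzyloxy)-4-{[2-(benzyloxy)-4-{[2-(benzyloxy)-4,5-dimethoxy-6-methylbenzoyl]oxy}-6-methylbenzoyl]oxy}-6-methylbenzoate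
Product: 25 2-hydroxy-4-{[2-hydroxy-4-{[2-hydroxy-4,5-dimethoxy-6-methylbenzoyl]oxy}-6-methylbenzoyl]oxy}-6-methylbenzoic acid
Conditions: H2 (1 atm), 10% Pd/C, EtOAc, rt
Reagents that add atoms: none
Why: Hydrogenolysis of the four benzylic C–O bonds on Pd/C in a neutral aprotic solvent; aryl esters, aryl methyl ethers and the salicylic acid are not reduced.

## Compound list

1 | dibenzyl 3-oxopentanedioate | O=C(CC(=O)OCc1ccccc1)CC(=O)OCc1ccccc1 | starting material
2 | acetyl chloride | CC(=O)Cl | starting material
3 | dibenzyl 2-acetyl-3-oxopentanedioate (drawn as the triketo form) | CC(=O)C(C(=O)OCc1ccccc1)C(=O)CC(=O)OCc1ccccc1 | intermediate (not isolated)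
4 | benzyl 4-hydroxy-2-methyl-6-oxo-6H-pyran-3-carboxylate | Cc1oc(=O)cc(O)c1C(=O)OCc1ccccc1 | intermediate
5 | benzyl 4-(benzyloxy)-2-methyl-6-oxo-6H-pyran-3-carboxylate | Cc1oc(=O)cc(OCc2ccccc2)c1C(=O)OCc1ccccc1 | intermediate
6 | trimethylsilyl acetate | CC(=O)O[Si](C)(C)C | starting material
7 | 1,1-bis[(trimethylsilyl)oxy]ethene (ketene bis(trimethylsilyl) acetal) | C=C(O[Si](C)(C)C)O[Si](C)(C)C | intermediate
8 | benzyl 5-(benzyloxy)-1-methyl-3-oxo-8,8-bis[(trimethylsilyl)oxy]-2-oxabicyclo[2.2.2]oct-5-ene-6-carboxylate (racemic, one enantiomer drawn) | C[C@@]12OC(=O)[C@@H](C(OCc3ccccc3)=C1C(=O)OCc1ccccc1)C(O[Si](C)(C)C)(O[Si](C)(C)C)C2 | intermediate (not isolated)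
9 | benzyl 6-(benzyloxy)-2-methyl-4,4-bis[(trimethylsilyl)oxy]cyclohexa-1,5-diene-1-carboxylate | CC1=C(C(=O)OCc2ccccc2)C(OCc2ccccc2)=CC(O[Si](C)(C)C)(O[Si](C)(C)C)C1 | intermediate (not isolated)
10 | benzyl 2-(benzyloxy)-6-methyl-4-[(trimethylsilyl)oxy]benzoate | Cc1cc(O[Si](C)(C)C)cc(OCc2ccccc2)c1C(=O)OCc1ccccc1 | intermediate (not isolated)
11 | benzyl 2-(benzyloxy)-4-hydroxy-6-methylbenzoate | Cc1cc(O)cc(OCc2ccccc2)c1C(=O)OCc1ccccc1 | intermediate
12 | 1,2-dimethoxy-3-methylbenzene | COc1cccc(C)c1OC | starting material
13 | 2-(3,4-dimethoxy-5-methylphenyl)-4,4,5,5-tetramethyl-1,3,2-dioxaborolane | COc1cc(B2OC(C)(C)C(C)(C)O2)cc(C)c1OC | intermediate (not isolated)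
14 | 3,4-dimethoxy-5-methylphenol | COc1cc(O)cc(C)c1OC | intermediate
15 | 2-hydroxy-4,5-dimethoxy-6-methylbenzaldehyde | COc1cc(O)c(C=O)c(C)c1OC | intermediate
16 | 2-(benzyloxy)-4,5-dimethoxy-6-methylbenzaldehyde | COc1cc(OCc2ccccc2)c(C=O)c(C)c1OC | intermediate
17 | 2-(benzyloxy)-4,5-dimethoxy-6-methylbenzoic acid | COc1cc(OCc2ccccc2)c(C(=O)O)c(C)c1OC | intermediate
18 | 2,4-dihydroxy-6-methylbenzaldehyde | Cc1cc(O)cc(O)c1C=O | starting material
19 | 2-(benzyloxy)-4,5-dimethoxy-6-methylbenzoyl chloride | COc1cc(OCc2ccccc2)c(C(=O)Cl)c(C)c1OC | intermediate (not isolated)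
20 | 4-formyl-3-hydroxy-5-methylphenyl 2-(benzyloxy)-4,5-dimethoxy-6-methylbenzoate | COc1cc(OCc2ccccc2)c(C(=O)Oc2cc(C)c(C=O)c(O)c2)c(C)c1OC | intermediate
21 | 3-(benzyloxy)-4-formyl-5-methylphenyl 2-(benzyloxy)-4,5-dimethoxy-6-methylbenzoate | COc1cc(OCc2ccccc2)c(C(=O)Oc2cc(C)c(C=O)c(OCc3ccccc3)c2)c(C)c1OC | intermediate
22 | 2-(benzyloxy)-4-{[2-(benzyloxy)-4,5-dimethoxy-6-methylbenzoyl]oxy}-6-methylbenzoic acid | COc1cc(OCc2ccccc2)c(C(=O)Oc2cc(C)c(C(=O)O)c(OCc3ccccc3)c2)c(C)c1OC | intermediate
23 | 3-(benzyloxy)-4-(chlorocarbonyl)-5-methylphenyl 2-(benzyloxy)-4,5-dimethoxy-6-methylbenzoate | COc1cc(OCc2ccccc2)c(C(=O)Oc2cc(C)c(C(=O)Cl)c(OCc3ccccc3)c2)c(C)c1OC | intermediate (not isolated)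
24 | benzyl 2-(benzyloxy)-4-{[2-(benzyloxy)-4-{[2-(benzyloxy)-4,5-dimethoxy-6-methylbenzoyl]oxy}-6-methylbenzoyl]oxy}-6-methylbenzoate | COc1cc(OCc2ccccc2)c(C(=O)Oc2cc(C)c(C(=O)Oc3cc(C)c(C(=O)OCc4ccccc4)c(OCc4ccccc4)c3)c(OCc3ccccc3)c2)c(C)c1OC | intermediate
25 | 2-hydroxy-4-{[2-hydroxy-4-{[2-hydroxy-4,5-dimethoxy-6-methylbenzoyl]oxy}-6-methylbenzoyl]oxy}-6-methylbenzoic acid (CNP0139469.0) | COc1cc(O)c(C(=O)Oc2cc(C)c(C(=O)Oc3cc(C)c(C(=O)O)c(O)c3)c(O)c2)c(C)c1OC | target

## Step count and least certain steps

Total: 13 steps. Longest linear sequence: 9 steps (steps 5 to 13, from 12 to 25). The ring C branch is 5 steps in its longest line (steps 1, 2, 4, 12, 13), with step 3 as a one-step side branch.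

Step 4 (key step). The cycloaddition may fail to start, because the O4 ether raises the diene energy and the attacked carbon bears a methyl group. Alternatively the first-formed Michael adduct may open by beta-elimination of the lactone carboxylate instead of closing, and on long heating 7 may be lost by oxygen-to-carbon silyl migration. A first remedy within the same approach is ZnBr2 catalysis in CH2Cl2 at rt. The fallback gives up the pyranone and brings ring C in at the aldehyde level, as was done for ring B. It sets out from 23 (made from 22 as in step 12) and 18, which are joined with Et3N and DMAP at O4 to give 4-formyl-3-hydroxy-5-methylphenyl 2-(benzyloxy)-4-{[2-(benzyloxy)-4,5-dimethoxy-6-methylbenzoyl]oxy}-6-methylbenzoate F1. Pinnick oxidation of F1 would give 4-{[2-(benzyloxy)-4-{[2-(benzyloxy)-4,5-dimethoxy-6-methylbenzoyl]oxy}-6-methylbenzoyl]oxy}-2-hydroxy-6-methylbenzoic acid F2, and hydrogenolysis of F2 over Pd/C comes back to the route at 25.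

Step 1. Acetylation may go to oxygen or occur twice, and in the second stage the liberated benzyl alcohol with DBU may remove the acetyl group again (retro-Claisen cleavage) faster than the lactone closes. The fallback builds the same ring by a different bond set: commercial benzyl 3-oxobutanoate (CC(=O)CC(=O)OCc1ccccc1) and malonyl dichloride (O=C(Cl)CC(=O)Cl) are condensed without base, with C-acylation at the active methylene and O-acylation of the enol, a known entry to 4-hydroxy-6-methyl-2-pyranone-5-carboxylates. It replaces 1, 2 and 3, sets out from these two purchased compounds and comes back at 4; it makes no new compound (F0).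

Step 6. Formylation may also occur at the other ortho carbon (between hydroxyl and methoxy), or the reaction may stop at the benzylic alcohol and form diarylmethanes. The fallback introduces the carboxyl carbon as CO2 on an aryllithium. It sets out from 14, which is benzylated (BnBr, K2CO3) to 5-(benzyloxy)-1,2-dimethoxy-3-methylbenzene F3. F3 is brominated para to the in-plane methoxy group (N-bromosuccinimide, MeCN, 0 °C) to give 1-(benzyloxy)-2-bromo-4,5-dimethoxy-3-methylbenzene F4, and bromine–lithium exchange (n-BuLi, THF, −78 °C) followed by CO2 returns to the route at 17.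

Step 10. Carbonate or the phenoxide of 20 may cleave or transfer the aryl ester while the chelated phenol alkylates slowly. The fallback leaves O2 of ring B unprotected. It sets out from 20, which is oxidised under Pinnick conditions to 4-{[2-(benzyloxy)-4,5-dimethoxy-6-methylbenzoyl]oxy}-2-hydroxy-6-methylbenzoic acid F5. F5 is condensed with 11 by trifluoroacetic anhydride in toluene (the hydrogen-bonded ortho hydroxyl is a poor nucleophile) to give benzyl 2-(benzyloxy)-4-{[4-{[2-(benzyloxy)-4,5-dimethoxy-6-methylbenzoyl]oxy}-2-hydroxy-6-methylbenzoyl]oxy}-6-methylbenzoate F6, and hydrogenolysis of F6 comes back at 25.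

Step 12. Acyl transfer at the carbonyl flanked by benzyloxy and methyl may be slow, so that hydrolysis of 23 or attack of the phenoxide of 11 on the ring A ester gains ground. The fallback changes the activation from addition–elimination to ionisation. It sets out from 22, which with trifluoroacetic anhydride in toluene forms 2-(benzyloxy)-4-{[2-(benzyloxy)-4,5-dimethoxy-6-methylbenzoyl]oxy}-6-methylbenzoic trifluoroacetic anhydride F7. This electron-rich, doubly ortho-substituted mixed anhydride can deliver the acyl group as an acylium ion to 11, returning to the route at 24.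

## Further compounds

F1 | step 4 | 4-formyl-3-hydroxy-5-methylphenyl 2-(benzyloxy)-4-{[2-(benzyloxy)-4,5-dimethoxy-6-methylbenzoyl]oxy}-6-methylbenzoate | COc1cc(OCc2ccccc2)c(C(=O)Oc2cc(C)c(C(=O)Oc3cc(C)c(C=O)c(O)c3)c(OCc3ccccc3)c2)c(C)c1OC
F2 | step 4 | 4-{[2-(benzyloxy)-4-{[2-(benzyloxy)-4,5-dimethoxy-6-methylbenzoyl]oxy}-6-methylbenzoyl]oxy}-2-hydroxy-6-methylbenzoic acid | COc1cc(OCc2ccccc2)c(C(=O)Oc2cc(C)c(C(=O)Oc3cc(C)c(C(=O)O)c(O)c3)c(OCc3ccccc3)c2)c(C)c1OC
F0 | step 1 | none | none
F3 | step 6 | 5-(benzyloxy)-1,2-dimethoxy-3-methylbenzene | COc1cc(OCc2ccccc2)cc(C)c1OC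
F4 | step 6 | 1-(benzyloxy)-2-bromo-4,5-dimethoxy-3-methylbenzene | COc1cc(OCc2ccccc2)c(Br)c(C)c1OC
F5 | step 10 | 4-{[2-(benzyloxy)-4,5-dimethoxy-6-methylbenzoyl]oxy}-2-hydroxy-6-methylbenzoic acid | COc1cc(OCc2ccccc2)c(C(=O)Oc2cc(C)c(C(=O)O)c(O)c2)c(C)c1OC
F6 | step 10 | benzyl 2-(benzyloxy)-4-{[4-{[2-(benzyloxy)-4,5-dimethoxy-6-methylbenzoyl]oxy}-2-hydroxy-6-methylbenzoyl]oxy}-6-methylbenzoate | COc1cc(OCc2ccccc2)c(C(=O)Oc2cc(C)c(C(=O)Oc3cc(C)c(C(=O)OCc4ccccc4)c(OCc4ccccc4)c3)c(O)c2)c(C)c1OC
F7 | step 12 | 2-(benzyloxy)-4-{[2-(benzyloxy)-4,5-dimethoxy-6-methylbenzoyl]oxy}-6-methylbenzoic trifluoroacetic anhydride | COc1cc(OCc2ccccc2)c(C(=O)Oc2cc(C)c(C(=O)OC(=O)C(F)(F)F)c(OCc3ccccc3)c2)c(C)c1OC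
A1 | alternative 1 | benzyl trans-2-hydroxy-5-methoxy-6-methyl-4-oxocyclohex-1-ene-1-carboxylate (racemic, one enantiomer drawn) | O=C(OCc1ccccc1)C1=C(O)CC(=O)[C@H](OC)[C@H]1C
A2 | alternative 1 | benzyl 3-oxobutanoate | CC(=O)CC(=O)OCc1ccccc1
A3 | alternative 1 | methyl (Z)-2-methoxybut-2-enoate | C/C=C(\OC)C(=O)OC
A4 | alternative 2 | benzyl 2-(benzyloxy)-4-{[2-(benzyloxy)-4-{[2-hydroxy-4,5-dimethoxy-6-methylbenzoyl]oxy}-6-methylbenzoyl]oxy}-6-methylbenzoate | COc1cc(O)c(C(=O)Oc2cc(C)c(C(=O)Oc3cc(C)c(C(=O)OCc4ccccc4)c(OCc4ccccc4)c3)c(OCc3ccccc3)c2)c(C)c1OC
A5 | alternative 2 | pentacarbonyl[methoxy(1-methoxyethenyl)methylidene]chromium, (CO)5Cr=C(OMe)C(OMe)=CH2 | C=C(OC)C(OC)=[Cr](=C=O)(=C=O)(=C=O)(=C=O)=C=O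
A6 | alternative 2 | benzyl 2-(benzyloxy)-4-{[2-(benzyloxy)-4-(but-2-ynoyloxy)-6-methylbenzoyl]oxy}-6-methylbenzoate | CC#CC(=O)Oc1cc(C)c(C(=O)Oc2cc(C)c(C(=O)OCc3ccccc3)c(OCc3ccccc3)c2)c(OCc2ccccc2)c1
A7 | alternative 3 | benzyl 2-hydroxy-6-methyl-4-[(triisopropylsilyl)oxy]benzoate | Cc1cc(O[Si](C(C)C)(C(C)C)C(C)C)cc(O)c1C(=O)OCc1ccccc1
A8 | alternative 3 | benzyl (2E)-5-diazo-3-methyl-4-oxopent-2-enoate | [N-]=[N+]=CC(=O)/C(C)=C/C(=O)OCc1ccccc1
A9 | alternative 3 | (ethynyloxy)tri(propan-2-yl)silane | C#CO[Si](C(C)C)(C(C)C)C(C)C
A10 | alternative 3 | benzyl 2,4-dihydroxy-6-methylbenzoate | Cc1cc(O)cc(O)c1C(=O)OCc1ccccc1
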